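Time comes first. In Tuesday's flask at 48 °C, target reads 40% after 10.0 s and 59% after 90.0 s, though the dose runs for 2.5 min.

| setting | Friday's | Tuesday's | Thursday's | alder | ash | oak | maple |
|---|---|---|---|---|---|---|---|
| starting material | 0.18 M | 0.18 M | 0.28 M | 0.50 M | 0.18 M | 0.10 M | 0.18 M |
| second substrate | 0.019 M (fed, over 2.5 min) | 0.12 M (fed, over 2.5 min) | 0.090 M (fed, over 2.5 min) | 0.0250 M (fed, over 2.5 min) | 0.150 M (fed, over 2.5 min) | 0.0900 M (fed, over 2.5 min) | 0.0900 M (fed, over 2.5 min) |
| capture agent | 0.018 M | 0.018 M | 0.018 M | 0.0180 M | 0.0180 M | 0.0180 M | 0.0180 M |
| free enzyme | 11 µM | 11 µM | 11 µM | 11 µM | 11 µM | 11 µM | 11 µM |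
| temperature | 15 °C | 48 °C | 15 °C | 0 °C | 30 °C | 60 °C | 30 °C |
| remark | run made earlier; the fed solution adds 1.0 times the starting volume | run made earlier; the fed solution adds 1.0 times the starting volume | run made earlier; the fed solution adds 1.0 times the starting volume | the fed solution adds 1.0 times the starting volume | the fed solution adds 1.0 times the starting volume | the fed solution adds 1.0 times the starting volume | the fed solution adds 1.0 times the starting volume |
| time |  |  |  | 4.0 min | 4.0 min | 4.0 min | 4.0 min |

Friday's run (percent of the starting material charged): time / min: target / % = 1.33: 26; 3.00: 30; 4.00: 29; 5.00: 31; 6.00: 29; 8.00: 30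

Tuesday's run (percent of the starting material charged): time / s: target / % = 10.0: 40; 12.0: 46; 20.0: 55; 30.0: 57; 60.0: 58; 90.0: 59

Thursday's run (percent of the starting material charged): time / min: target / % = 0.667: 13; 2.00: 11; 4.00: 12; 6.00: 12; 8.00: 13

(readings scatter by 1.5 percentage points)

- charges are per starting volume, the dose included; the dosed solution carries all of it
- the numbers in the tables scatter with a standard deviation of 1.5 percentage points
- a reading or a percentage of target counts all its forms, free or not

- the flasks put in order of amount of target, in percent of the starting material charged, best first, at 4.0 min (alder / ash / oak / maple)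
- the amount of target, in percent of the starting material charged of the flask you put first, at 4.0 min
- the amount of target, in percent of the starting material charged of the flask you put last, at 4.0 min

1. Friday's flask levels near 30%, which leaves about 70.0% of its starting material unconverted by the balance. Its target, 0.0540 M, exceeds the 0.019 M of second substrate charged, so second substrate is not the limiting reagent. I conclude that the enzyme in Friday's flask stops working.

2. Two times matter. The working life is the plateau divided by the first slope; Tuesday's readings give 14.7 s. The dosing time is 2.5 min, or 10.2 working lives.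

3. Because Tuesday's working life is shorter than the dosing time, the enzyme in that flask works early in the feed, while the dosed amount of second substrate climbs in proportion to time. I assume that its death follows accumulated exposure, which grows as feed rate times time squared. At fixed temperature and fixed [starting material], the working life then goes as the inverse square root of the charge, and the plateau is rate times working life.

4. At fixed temperature and fixed [starting material], the plateau ratio of two flasks is therefore the square root of the inverse ratio of their charges. Maple over ash gives 1.29. Friday against Thursday is a loose test, since [starting material] differs: 1.61 in target concentration, against 2.18 by the rule.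

5. Tuesday stands above Friday despite its larger charge, so I expect warmth to help. I put oak, at 60 °C, first and alder, at 0 °C, last.

6. The forecast reads oak > maple > ash > alder, with 84% and 8% at the two ends, on the ground that “The enzyme appears to die in proportion to accumulated dosed substrate”.

7. The flasks give oak > maple > ash > alder, with 66.7% and 6.73% at the ends.

    free enzyme → unfolded enzyme (k = 0.00179 min⁻¹, Ea = 221 kJ mol⁻¹)
    starting material + free enzyme ⇌ complex A (K = 9.05 M⁻¹, k = 26800 M⁻¹ s⁻¹, Ea = 34.0 kJ mol⁻¹, ΔH = −32.0 kJ mol⁻¹)
    complex A → free enzyme + target (k = 32900 min⁻¹, Ea = 66.0 kJ mol⁻¹)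
    second substrate + free enzyme ⇌ complex B (K = 16.7 M⁻¹, k = 4.43 × 10⁵ M⁻¹ min⁻¹, Ea = 33.0 kJ mol⁻¹, ΔH = −38.0 kJ mol⁻¹)
    complex B → free enzyme + second product (k = 3710 min⁻¹, Ea = 65.0 kJ mol⁻¹)
    capture agent + complex B → trapped intermediate (k = 4050 M⁻¹ min⁻¹, Ea = 35.0 kJ mol⁻¹)
    crystals ⇌ target, rate k7*(cs7 - [target]) while solid is left; crystals form when [target] > cs7 (solubility = 0.140 M, k = 1.25 min⁻¹)
    (constants at 30 °C)

Maple stands at 32.3% and ash at 25.6%, a ratio of 1.26 against the plateau ratio of 1.29. Maple's recipe with second substrate at 0.0250 M ends at 55.3%, which is 1.71 times maple, where the same rule gives 1.90. In oak, the half-life of free enzyme by unfolding alone is 0.14 min, shorter than the dosing time of 2.5 min. After 4.00 min, oak holds 59.2% of its catalyst as unfolded enzyme and 40.8% as trapped intermediate.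

(All runs come from a simulation on assumed constants; scatter was added.)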